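**Retrosynthetic overview**
1. Target 1 ⇒ a C3‑demethyl tricyclic enone alcohol, by C9 angeloylation and by methyl addition followed by oxidative 1,3‑carbonyl transposition.
2. Cyclobutane (last ring): the C4–C10 bond, from Lewis‑acid opening of a 9,10‑epoxide at its tertiary carbon by the C4 silyl enol ether of a cis‑fused six/seven (himachalane‑type) epoxy enone. This is the laboratory counterpart of the himachalyl → longipinyl cation closure.
3. Seven‑membered ring: ring‑closing metathesis forming C9=C10, then convex‑face epoxidation.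
4. Six‑membered ring: Diels–Alder reaction of an aminosiloxy diene with an enantioenriched α,β‑unsaturated δ‑lactone. The lactone is a temporary ring that fixes the cis C5/C11 relationship and relays the C7 stereocentre; its carbonyl carbon becomes C10.
5. Ring order: δ‑lactone (temporary) → six → seven → four. The C7 stereocentre comes from an asymmetric allylboration.

**Assumptions.** Locants C1–C11 are those of the longipinane skeleton of the target and are kept for every intermediate: C1 = ketone carbon of the target, C3 = C–Me of the enone, C6 = CMe2, C7 = CH–O‑senecioyl, C9 = CH–O‑angeloyl, C10 = quaternary C–Me, C4/C5/C10/C11 = cyclobutane. The allylborane of step 2 is the enantiomer made from (−)‑α‑pinene (sold as (+)‑Ipc2B(allyl); it gives (+)‑isopinocampheol on oxidation). This allylborane, the aminosiloxy diene, the Tebbe reagent, senecioic acid and angelic acid are bought.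

Step 1
Reactants: 2 isobutyraldehyde; 3 methyl acrylate
Product: 6 methyl 4,4-dimethyl-5-oxopentanoate, via enamine 4 (not isolated), via aminocyclobutane ester 5 (not isolated)
Conditions: pyrrolidine, PhMe, Dean–Stark; 3, MeCN, reflux; then aq. AcOH, 60 °C
Reagents that add atoms: water, O
Why: Stork enamine Michael addition (through the known enamine–acrylate cyclobutane adduct, opened on hydrolysis) gives the α‑quaternary aldehyde ester that carries C5–C7, C10, C11 and the gem‑dimethyl group.

Step 2
Reactants: 6 methyl 4,4-dimethyl-5-oxopentanoate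
Product: 8 (6R)-5,5-dimethyl-6-(prop-2-en-1-yl)oxan-2-one, via hydroxy ester 7 (not isolated)
Conditions: (+)-Ipc2B(allyl) [from (−)-α-pinene], Et2O, −78 °C; NaOH, H2O2, 0 °C; then TsOH (cat.), PhMe, 50 °C
Reagents that add atoms: (+)-B-allyldiisopinocampheylborane [from (−)-α-pinene], C=CCB([C@H]1C[C@H]2C[C@H](C2(C)C)[C@@H]1C)[C@H]1C[C@H]2C[C@H](C2(C)C)[C@@H]1C
Why: Brown asymmetric allylboration (reagent‑controlled Re‑face addition to the α‑quaternary aldehyde through a chair transition state) sets C7 as R, and the δ‑hydroxy ester lactonises under acid.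

Step 3
Reactants: 8 (6R)-5,5-dimethyl-6-(prop-2-en-1-yl)oxan-2-one
Product: 10 (6R)-5,5-dimethyl-6-(prop-2-en-1-yl)-5,6-dihydro-2H-pyran-2-one, via selenide 9 (not isolated)
Conditions: LiN(iPr)2, THF, −78 °C; PhSeBr; then H2O2, pyridine, CH2Cl2, 0 °C → rt
Reagents that add atoms: none
Why: α‑Selenenylation and selenoxide syn‑elimination can only give the endocyclic C11=C5 alkene, which makes the lactone a cis‑locked dienophile.

Step 4
Reactants: 10 (6R)-5,5-dimethyl-6-(prop-2-en-1-yl)-5,6-dihydro-2H-pyran-2-one; 11 (E)-3-(tert-butyldimethylsilyloxy)-N,N-dimethylbuta-1,3-dien-1-amine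
Product: 12 cis-fused aminosiloxy cycloadduct lactone (new carbocycle anti to the allyl group; H5 and H11 syn to it; NMe2 cis to the lactone carbonyl)
Conditions: PhMe, 110 °C, sealed tube
Reagents that add atoms: none
Why: Diels–Alder reaction of the aminosiloxy (Rawal) diene: its CH2 terminus bonds to the β‑carbon C5 and its amino terminus to C11, the ring dienophile enforces the cis C5/C11 fusion, and the diene adds endo to the face anti to the C7 allyl group and the pseudo‑axial C6 methyl, which sets C5 and C11 from C7.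

Step 5
Reactants: 12 cis-fused aminosiloxy cycloadduct lactone
Product: 13 C11-acetyl C7-carbinol (ring-opened lactone)
Conditions: MeLi (1.1 equiv), THF, −78 °C; pH 7 buffer
Reagents that add atoms: methyllithium, [Li]C
Why: Mono‑addition of MeLi to the δ‑lactone (the tetrahedral adduct does not collapse at −78 °C) turns the lactone carbonyl into the C10 methyl ketone and frees the C7 hydroxyl, while the silyl enol ether masks the ring ketone.

Step 6
Reactants: 13 C11-acetyl C7-carbinol
Product: 14 C11-isopropenyl C7-carbinol (silyl enol ether and NMe2 retained)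
Conditions: Tebbe reagent Cp2Ti(μ-Cl)(μ-CH2)AlMe2 (3 equiv), pyridine, THF–PhMe, −40 → 0 °C; aq. NaOH
Reagents that add atoms: Tebbe reagent, C[Al-]1(C)C[Ti]([Cl+]1)(C1C=CC=C1)C1C=CC=C1
Why: Tebbe methylenation (titanium methylidene [2+2] with the ketone, then cycloreversion) is non‑basic, so the β‑amino ketone does not eliminate and the epimerisable C11 centre is kept while the isopropenyl group (C10 with its methyl) is installed; the excess reagent covers the free hydroxyl.

Step 7
Reactants: 14 C11-isopropenyl C7-carbinol; 15 senecioic acid (3-methylbut-2-enoic acid)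
Product: 17 (4R,5S)-4-(prop-1-en-2-yl)-5-[(3R)-2-methyl-3-(3-methylbut-2-enoyloxy)hex-5-en-2-yl]cyclohex-2-en-1-one, via ester 16 (not isolated)
Conditions: 15, 2,4,6-Cl3C6H2COCl, Et3N, PhMe, rt; 14, DMAP, 40 °C; then 1 M HCl, THF, 0 °C
Reagents that add atoms: none
Why: Yamaguchi esterification puts the senecioate on the hindered C7 alcohol without deconjugation, and the acid then hydrolyses the silyl enol ether and eliminates dimethylamine (E1cB) to reveal the C3(=O)–C2=C1 enone.

Step 8
Reactants: 17 dienone ester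
Product: 18 cis-fused bicyclic dienone senecioate (5S,7R,11R; C3 ketone; C1=C2 and C9=C10 alkenes)
Conditions: second-generation Hoveyda–Grubbs catalyst (H2IMes)Cl2Ru(=CH-C6H4-2-OiPr) (5 mol %), 1,4-benzoquinone (10 mol %), PhMe (5 mM), 80 °C
Reagents that add atoms: none
Why: Ring‑closing metathesis of the allyl and isopropenyl groups closes the seven‑membered ring as the trisubstituted C9=C10 alkene; the enone and the senecioate alkenes are inert and benzoquinone suppresses alkene migration.

Step 9
Reactants: 18 cis-fused bicyclic dienone senecioate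
Product: 19 9,10-epoxy enone (5S,7R,9R,10S,11R)
Conditions: mCPBA, NaHCO3, CH2Cl2, 0 °C
Reagents that add atoms: mCPBA, OOC(=O)c1cccc(Cl)c1
Why: Prilezhaev epoxidation takes only the electron‑rich C9=C10 alkene, from the convex face anti to both the six‑membered ring and the C7 ester, which places the epoxide oxygen trans to C4.

Step 10
Reactants: 19 9,10-epoxy enone
Product: 21 3-demethyl-9-hydroxy-7-senecioyloxylongipin-1-en-3-one (4S,5R,7R,9R,10S,11R), via silyl dienol ether 20 (not isolated)
Conditions: LiN(iPr)2, TMSCl, THF, −78 °C; solvent switch; MeAlCl2 (1.5 equiv), CH2Cl2, −78 → −40 °C; aq. HCl work-up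
Reagents that add atoms: none
Why: Proposed new method: kinetic α′‑deprotonation gives the C4 silyl enol ether regiospecifically, MeAlCl2 then polarises the C10–O bond into an incipient tertiary (himachalyl‑type) cation, and C4, held about 3 Å away by the cis ring fusion, attacks anti to the leaving oxygen in a 4‑exo closure (inversion at C10, C9–O retained, C4 set by the only reachable face) before loss of the silyl group restores the enone; the closest known reactions are MeAlCl2 epoxide‑initiated cation–olefin cyclisations terminated by silyl enol ethers (Mukaiyama‑type) and the Stork epoxynitrile cyclisation to cyclobutanes.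

Step 11
Reactants: 21 tricyclic enone alcohol; 22 angelic acid ((Z)-2-methylbut-2-enoic acid)
Product: 23 9-angelate of 21
Conditions: 22, 2,4,6-Cl3C6H2COCl, Et3N, PhMe, rt; then 21, 80 °C
Reagents that add atoms: none
Why: Yamaguchi mixed‑anhydride acylation without DMAP esterifies the hindered C9 alcohol while keeping the Z (angelate) geometry.

Step 12
Reactants: 23 9-angelate
Product: 24 tertiary allylic alcohol (C3 methyl carbinol, 3S; C1=C2 alkene)
Conditions: CeCl3, MeLi, THF, −78 °C
Reagents that add atoms: methylcerium dichloride (from MeLi and CeCl3), C[Ce](Cl)Cl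
Why: Imamoto organocerium 1,2‑addition to the enone carbonyl, from the C5–H side anti to the C10 methyl, installs the C3 methyl group without touching the two hindered unsaturated esters; the new carbinol centre is destroyed in the next step.

Step 13
Reactants: 24 tertiary allylic alcohol
Product: 1 (4R,5S,7R,9R,10R,11R)-9-angeloyloxy-7-senecioyloxylongipin-2-en-1-one
Conditions: pyridinium chlorochromate [C5H5NH][CrO3Cl], NaOAc, 4 Å MS, CH2Cl2, 0 °C → rt
Reagents that add atoms: pyridinium chlorochromate, [O-][Cr](=O)(=O)Cl.c1cc[nH+]cc1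
Why: Dauben–Babler oxidative 1,3‑transposition (allylic chromate [3,3] shift, then oxidation) moves the oxygen to C1 and leaves the C2=C3(Me) alkene, the same change as apoverbenone → verbenone.

**Compound list**
1 | (4R,5S,7R,9R,10R,11R)-9-angeloyloxy-7-senecioyloxylongipin-2-en-1-one | C/C=C(/C)C(=O)O[C@@H]1C[C@@H](OC(=O)C=C(C)C)C(C)(C)[C@@H]2[C@H]3C(=O)C=C(C)[C@@H]2[C@]31C | target
2 | isobutyraldehyde | CC(C)C=O | starting material
3 | methyl acrylate | C=CC(=O)OC | starting material
4 | 1-(2-methylprop-1-en-1-yl)pyrrolidine | CC(C)=CN1CCCC1 | intermediate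
5 | methyl 3,3-dimethyl-2-(pyrrolidin-1-yl)cyclobutane-1-carboxylate (diastereomer mixture) | COC(=O)C1CC(C)(C)C1N1CCCC1 | intermediate
6 | methyl 4,4-dimethyl-5-oxopentanoate | COC(=O)CCC(C)(C)C=O | intermediate
7 | methyl (5R)-5-hydroxy-4,4-dimethyloct-7-enoate | C=CC[C@@H](O)C(C)(C)CCC(=O)OC | intermediate
8 | (6R)-5,5-dimethyl-6-(prop-2-en-1-yl)oxan-2-one | C=CC[C@H]1OC(=O)CCC1(C)C | intermediate
9 | (6R)-5,5-dimethyl-3-(phenylselanyl)-6-(prop-2-en-1-yl)oxan-2-one (C3 epimers) | C=CC[C@H]1OC(=O)C([Se]c2ccccc2)CC1(C)C | intermediate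
10 | (6R)-5,5-dimethyl-6-(prop-2-en-1-yl)-5,6-dihydro-2H-pyran-2-one | C=CC[C@H]1OC(=O)C=CC1(C)C | intermediate
11 | (E)-3-(tert-butyldimethylsilyloxy)-N,N-dimethylbuta-1,3-dien-1-amine | CN(C)/C=C/C(=C)O[Si](C)(C)C(C)(C)C | starting material
12 | (3R)-3-allyl-6-(tert-butyldimethylsilyloxy)-8-(dimethylamino)-4,4-dimethyl-3,4,4a,5,8,8a-hexahydro-1H-isochromen-1-one; cis ring fusion; carbocycle anti to allyl (H-4a and H-8a syn to allyl); NMe2 cis to C-1 | C=CC[C@H]1OC(=O)[C@@H]2[C@H](N(C)C)C=C(O[Si](C)(C)C(C)(C)C)C[C@@H]2C1(C)C | intermediate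
13 | C11-acetyl C7-carbinol from opening of 12 (cyclohexene silyl enol ether with NMe2, acetyl and the 3-hydroxy-2-methylhex-5-en-2-yl chain) | CC(=O)[C@@H]1[C@H](N(C)C)C=C(O[Si](C)(C)C(C)(C)C)C[C@@H]1C(C)(C)[C@H](O)CC=C | intermediate
14 | C11-isopropenyl analogue of 13 | C=C(C)[C@@H]1[C@H](N(C)C)C=C(O[Si](C)(C)C(C)(C)C)C[C@@H]1C(C)(C)[C@H](O)CC=C | intermediate
15 | senecioic acid (3-methylbut-2-enoic acid) | CC(C)=CC(=O)O | starting material
16 | C7 senecioate of 14 | C=C(C)[C@@H]1[C@H](N(C)C)C=C(O[Si](C)(C)C(C)(C)C)C[C@@H]1C(C)(C)[C@H](OC(=O)C=C(C)C)CC=C | intermediate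
17 | (4R,5S)-4-(prop-1-en-2-yl)-5-[(3R)-2-methyl-3-(3-methylbut-2-enoyloxy)hex-5-en-2-yl]cyclohex-2-en-1-one | C=C(C)[C@@H]1C=CC(=O)C[C@@H]1C(C)(C)[C@@H](CC=C)OC(=O)C=C(C)C | intermediate
18 | cis-fused six/seven bicyclic dienone (5S,7R,11R): C3 ketone, C1=C2, C9=C10(Me), C6 gem-dimethyl, C7 senecioate | CC1=CC[C@@H](OC(=O)C=C(C)C)C(C)(C)[C@H]2CC(=O)C=C[C@@H]12 | intermediate
19 | 9,10-epoxide of 18 (5S,7R,9R,10S,11R); epoxide oxygen trans to C4, C1 and the C7 ester | O1[C@@H]2C[C@@H](OC(=O)C=C(C)C)C(C)(C)[C@H]3CC(=O)C=C[C@H]3[C@]12C | intermediate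
20 | C3 trimethylsilyl dienol ether of 19 (C4=C3(OSiMe3)–C2=C1) | O1[C@@H]2C[C@@H](OC(=O)C=C(C)C)C(C)(C)[C@H]3C=C(O[Si](C)(C)C)C=C[C@H]3[C@]12C | intermediate
21 | 3-demethyl-9-hydroxy-7-senecioyloxylongipin-1-en-3-one (4S,5R,7R,9R,10S,11R) | O[C@@H]1C[C@@H](OC(=O)C=C(C)C)C(C)(C)[C@@H]2[C@H]3C=CC(=O)[C@@H]2[C@]31C | intermediate
22 | angelic acid ((Z)-2-methylbut-2-enoic acid) | C/C=C(/C)C(=O)O | starting material
23 | 9-angelate of 21 | C/C=C(/C)C(=O)O[C@@H]1C[C@@H](OC(=O)C=C(C)C)C(C)(C)[C@@H]2[C@H]3C=CC(=O)[C@@H]2[C@]31C | intermediate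
24 | C3 methyl carbinol of 23 (3S; methyl anti to the C10 methyl) | C/C=C(/C)C(=O)O[C@@H]1C[C@@H](OC(=O)C=C(C)C)C(C)(C)[C@@H]2[C@H]3C=C[C@](C)(O)[C@@H]2[C@]31C | intermediate

**Count.** Total steps: 13. Longest linear sequence: 13 (from 2 and 3).

**Three steps most likely to fail, each with a fallback**

Step 10 (cyclobutane closure). The four‑membered ring must form faster than Meinwald rearrangement or E1 loss from the activated epoxide, and faster than participation by the C7 ester carbonyl at C9. The fallback sets out from 19 and comes back at 21. It drops the silyl enol ether and the Lewis acid and runs the closure as a base‑mediated, Stork‑type epoxide alkylation: KN(SiMe3)2 (1.05 equiv) in toluene, −78 → 60 °C, makes the kinetic potassium C4 enolate, whose carbon displaces the epoxide oxygen at C10 from the rear (4‑exo‑tet, SN2) and gives the alkoxide of 21 directly. This fallback makes no new compound F0.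

Step 4 (cycloaddition on a lactone whose β‑carbon is neopentyl). If the thermal reaction stalls, the fallback sets out from 10 and comes back at 17. The six‑membered ring is built stepwise by a Lewis‑acid‑mediated Mukaiyama–Michael/Michael sequence with 2-(tert-butyldimethylsilyloxy)buta-1,3-diene (C=CC(=C)O[Si](C)(C)C(C)(C)C; MeAlCl2, CH2Cl2, −78 °C), which gives the amine‑free cis‑fused silyl enol ether lactone F1. MeLi then gives the methyl ketone alcohol F2, Tebbe methylenation gives the isopropenyl alcohol F3, and Yamaguchi esterification with 15 gives the senecioate F4. Saegusa–Ito dehydrogenation of the regiodefined silyl enol ether (Pd(OAc)2, O2, DMSO) then gives enone 17.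

Step 13 (chromate transposition next to the strained cyclobutane, where an allylic cation could trigger Wagner–Meerwein shifts). The fallback sets out from 24 and comes back at 1. A Ph3SiOReO3‑catalysed 1,3‑hydroxyl transposition (Et2O, 0 °C) gives the secondary C1 allylic alcohol F5, which already has the C2=C3 methyl alkene, and neutral MnO2 oxidation (CH2Cl2, rt) then gives 1.

**Further compounds**
F1 | step 4 | (3R)-3-allyl-6-(tert-butyldimethylsilyloxy)-4,4-dimethyl-3,4,4a,5,8,8a-hexahydro-1H-isochromen-1-one (cis-fused; carbocycle anti to allyl, ring-fusion hydrogens syn to allyl) | C=CC[C@H]1OC(=O)[C@@H]2CC=C(O[Si](C)(C)C(C)(C)C)C[C@@H]2C1(C)C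
F2 | step 4 | C11-acetyl C7-carbinol from opening of F1 | CC(=O)[C@@H]1CC=C(O[Si](C)(C)C(C)(C)C)C[C@@H]1C(C)(C)[C@H](O)CC=C
F3 | step 4 | C11-isopropenyl analogue of F2 | C=C(C)[C@@H]1CC=C(O[Si](C)(C)C(C)(C)C)C[C@@H]1C(C)(C)[C@H](O)CC=C
F4 | step 4 | C7 senecioate of F3 | C=C(C)[C@@H]1CC=C(O[Si](C)(C)C(C)(C)C)C[C@@H]1C(C)(C)[C@H](OC(=O)C=C(C)C)CC=C
F0 | step 10 | none | none
F5 | step 13 | 9-angeloyloxy-7-senecioyloxylongipin-2-en-1-ol (C1 carbinol, either epimer) | C/C=C(/C)C(=O)O[C@@H]1C[C@@H](OC(=O)C=C(C)C)C(C)(C)[C@@H]2[C@H]3C(O)C=C(C)[C@@H]2[C@]31C
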